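I start from a neighbour of winter, the same closed stirred flask with 1.2 mM of Q in place of 5.00 mM. Less Q ought to leave more D, and before I know any result I want a number that says how much.

| setting | dusk | winter | summer | noon |
|---|---|---|---|---|
| X | 1.0 mM | 1.0 mM | 1.0 mM | 1.0 mM (fed, over 0.500 min) |
| J | 1.80 mM (fed, over 0.500 min) | 1.80 mM | 1.80 mM | 1.80 mM |
| Q | 5.00 mM | 5.00 mM | 5.00 mM | 5.00 mM |
| time | 1.0 min | 1.0 min |  | 1.0 min |
| remark | all but J at the start; J goes in evenly over 0.500 min, the run ends at 1.0 min | everything together in a closed stirred flask, run for 1.0 min | a single well-mixed tank run continuously and read at steady state, 1.0 min in it on average | all but X at the start; X goes in evenly over 0.500 min, the run ends at 1.0 min |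

    X + J ⇌ Q + D (K1 = 25, k1 = 150 M⁻¹ s⁻¹)
    L + J ⇌ Q + E (K2 = 5.4, k2 = 290 M⁻¹ s⁻¹)
    2 J → J2 (k3 = 80 M⁻¹ s⁻¹)
    D + J ⇌ Q + L (K4 = 1.8, k4 = 110 M⁻¹ s⁻¹)

- for a step with 2 of a species take k times the square, and two of it per event
- the stated concentrations are those of everything mixed, before any reaction; amounts are the same in each set-up
- the feed brings no volume worth counting
- run time (dusk): 1.0 min

- the set-up with the highest amount of D at the outlet or at the end, in percent of the X put in ("none" if the first two lie within 2 percentage points) (dusk / winter / summer / noon / none)
- amount of D at the outlet or at the end, in percent of the X put in, dusk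
- amount of D at the outlet or at the end, in percent of the X put in, winter
- amount of D at the outlet or at the end, in percent of the X put in, summer
- amount of D at the outlet or at the end, in percent of the X put in, noon

My first thought for winter is that J stands in excess, 1.80 mM on 1.0 mM of X, and that the first exchange has a constant of 25, so X should end as D. But at mixing, J goes into dimerisation 1.92 times as fast as into D, so this excess will not last.

A better guide has no time in it. I divide the forward rate of the first exchange by its backward rate, K[X][J]/([D][Q]), and set the quotient to one. That gives [D]/[X] = [J]/J*, where J* = [Q]/K is the balance J, the free J at which D and X stand equal, 0.200 mM at the charged Q.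

Does the balance have time to form? The return of D, pseudo-first-order at the charged Q, has a half-life of 23.1 s, shorter than the run, so I use it at the end of winter. Dimerisation alone leaves 0.0985 mM of J at 1.0 min, so [D]/[X] is 0.493 and D is 33.0% of the X. The objection is that D gives J back as it returns, which this J leaves out, so I hold that share as a floor for winter. L is no great correction, at 3.54% of D by its own balance.

For dusk, dimerisation matched against the feed holds J near 0.612 mM when the feed stops, and the remaining 0.500 min brings it to 0.155 mM, so D is 43.7%. X takes part of that feed, so this J may stand too high, but the order stays: dusk ends with more J than winter. For noon, the first half-life of J by dimerisation at its charge is 3.47 s, shorter than the feed of X over 0.500 min, so J dimerises while the X is still coming in, and I expect less D than in winter. The tank has feed and outflow, so I do not assume the balance there and leave it unreckoned.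

The forecast names dusk, with dusk 50%, winter 41%, summer 45% and noon 35%, on the grounds that “Slow feeding of J (dusk) does this best”.

The simulation gives dusk as best, with dusk 51.1%, winter 42.6%, summer 44.6% and noon 25.6%. In winter the relaxation half-life of the first exchange at the end, 0.0827 min, is short against 1.0 min, and there [D]/[X] reads 0.775 against a [J]/J* of 0.664, with J* taken at the Q then standing. In the neighbour with 1.2 mM of Q, J* at its final Q is 0.0771 mM, [J]/J* is 1.36, [D]/[X] reads 1.49, and D stands at 55.1%.

The rate constants are invented.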